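**Plan**

1. Retrosynthesis: the late cuts O–Si (C15), C3–OAc, C3–H, C4–CH3 and C8=C17 lead back to diketo ester 18. Ring A of 18 is cut at C1–C10 and ring B is contracted (C8–C9 cut, C8–C10 re-formed) to a cyclopentanone (C5, C6, C7, C8, C10). Then C9–C10, C3–C4 and C4–C5 are cut.
2. Enabling feature: C1–C10 is the central bond of the 1,6-dicarbonyl array C3(=O)–C2–C1–C10–C9–C8(=O), C8 being the later exocyclic methylene carbon. A β-keto radical at C10 can therefore add to C1 of a C3 vinyl ketone, and the C8–C9–C10 triad can pass through a cyclopropyloxy radical.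
3. Forward: 2-methylcyclopentenone plus malonate gives the five-membered ring with the C5 arm; acrolein supplies C1–C3; a Mukaiyama aldol attaches the geraniol-derived C9/C11–C16 aldehyde at C10.
4. Rings: in one step a C9 radical closes on the C8 carbonyl, the three-membered ring opens (the five-membered ring becomes six-membered ring B), and the tertiary C10 radical closes ring A at C1.
5. Stereochemistry: C5 from the catalytic asymmetric Michael addition; C10 from C5 in the chair transition state of ring A closure; C9 by equilibration next to the C8 ketone; C4 by methylation anti to the C10 methyl; C3 by equatorial hydride delivery; the E-alkene from geraniol.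
6. End game: Wittig at C8, C4 methylation, C3 reduction, acetylation, desilylation.

Key step: step 11

Remark: labdane numbering (C1–C20) is used for atoms at every stage; compounds 12–20 are carried as mixtures at the centres their SMILES leave open (all reset later); descriptor changes between 7 and 8 and between 20 and 21 reflect CIP priorities, not inversion.
Assumption: the quinine-derived ammonium salt of step 3 is taken to give the (1R,2S) adduct 7; if the sense of induction is the opposite, its quinidine-derived pseudoenantiomer is used.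

**Route**

Step 1
Reactants: 1 geraniol
Product: 2 tert-butyl{[(2E)-3,7-dimethylocta-2,6-dien-1-yl]oxy}diphenylsilane
Conditions: t-BuPh2SiCl, imidazole, DMF, 25 °C
Reagents that add atoms: tert-butyl(chloro)diphenylsilane, CC(C)(C)[Si](Cl)(c1ccccc1)c1ccccc1
Why: O-Silylation of the primary allylic alcohol masks the future C15 hydroxyl with a silyl ether that should survive Lewis acid, base, hydride and radical conditions until the last step.

Step 2
Reactants: 2 geranyl silyl ether
Product: 4 (4E)-6-[(tert-butyldiphenylsilyl)oxy]-4-methylhex-4-enal, via 6,7-epoxide 3 (not isolated)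
Conditions: mCPBA, CH2Cl2, 0 °C; then H5IO6, THF–H2O, 0 °C
Reagents that add atoms: 3-chloroperbenzoic acid, OOC(=O)c1cccc(Cl)c1
Why: Prilezhaev epoxidation should select the more electron-rich distal alkene (the other is deactivated by the allylic oxygen), and periodic acid cleavage of the epoxide then gives the aldehyde whose carbonyl carbon becomes C9, with the E-alkene (C13=C14) untouched.

Step 3
Reactants: 5 2-methylcyclopent-2-en-1-one; 6 dimethyl malonate
Product: 7 dimethyl 2-[(1R,2S)-2-methyl-3-oxocyclopentyl]propanedioate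
Conditions: N-(9-anthracenylmethyl)quininium chloride (10 mol %), K2CO3, toluene, −20 °C
Reagents that add atoms: none
Why: Catalytic asymmetric Michael addition under solid–liquid phase-transfer conditions, in which the chiral ammonium–malonate ion pair selects one face of the 2-alkyl enone and sets C5, the C10 methyl settling trans by equilibration.

Step 4
Reactants: 7 malonate adduct
Product: 8 methyl 2-[(1S,2S)-2-methyl-3-oxocyclopentyl]acetate
Conditions: NaCl, H2O, DMSO, 150 °C
Reagents that add atoms: none
Why: Krapcho dealkoxycarbonylation removes one malonate ester under near-neutral conditions that leave C5 (β to the ketone) untouched.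

Step 5
Reactants: 8 keto ester
Product: 9 methyl 2-[(1S)-2-methyl-3-(trimethylsilyloxy)cyclopent-2-en-1-yl]acetate
Conditions: Me3SiCl, NaI, Et3N, MeCN, 25 °C
Reagents that add atoms: chlorotrimethylsilane, C[Si](C)(C)Cl
Why: Silyl enol ether formation under equilibrating conditions should favour the tetrasubstituted C8=C10 enol ether, which masks the ketone for step 6 and fixes the regiochemistry of the aldol in step 7.

Step 6
Reactants: 9 silyl enol ether ester; 10 acrolein
Product: 13 methyl 2-[(1S)-2-methyl-3-(trimethylsilyloxy)cyclopent-2-en-1-yl]-3-(triethylsilyloxy)pent-4-enoate, via lithium ester enolate 11 (not isolated), via lithium aldolate 12 (not isolated)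
Conditions: LiN(i-Pr)2, THF, −78 °C; acrolein; then Et3SiCl, DMPU, −78 to −20 °C
Reagents that add atoms: chlorotriethylsilane, CC[Si](Cl)(CC)CC
Why: Aldol addition of the lithium ester enolate to acrolein (1,2-addition at low temperature) joins C3, C2 and C1 to C4, and silylation of the aldolate in the same flask protects the C3 oxygen; the new centres C3 and C4 need no control because both are reset later.

Step 7
Reactants: 13 silyl enol ether; 4 side-chain aldehyde
Product: 14 methyl 2-[(1S)-2-{(4E)-6-[(tert-butyldiphenylsilyl)oxy]-1-hydroxy-4-methylhex-4-en-1-yl}-2-methyl-3-oxocyclopentyl]-3-(triethylsilyloxy)pent-4-enoate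
Conditions: BF3·OEt2, CH2Cl2, −78 °C
Reagents that add atoms: none
Why: Mukaiyama aldol addition of the tetrasubstituted silyl enol ether forms C9–C10 and the quaternary C10, the aldehyde being expected to enter anti to the C5 arm; neither new centre matters, since C10 becomes a radical centre and C9 an epimerisable α-carbon in step 11.

Step 8
Reactants: 14 aldol adduct
Product: 15 methyl 2-[(1S)-2-{(4E)-6-[(tert-butyldiphenylsilyl)oxy]-4-methyl-1-[(phenoxycarbonothioyl)oxy]hex-4-en-1-yl}-2-methyl-3-oxocyclopentyl]-3-(triethylsilyloxy)pent-4-enoate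
Conditions: PhOC(S)Cl, pyridine, DMAP (cat.), CH2Cl2, 25 °C
Reagents that add atoms: O-phenyl carbonochloridothioate, S=C(Cl)Oc1ccccc1
Why: O-Thioacylation of the C9 hydroxyl installs the radical leaving group of a Barton–McCombie deoxygenation under weakly basic conditions that should not trigger retro-aldol cleavage.

Step 9
Reactants: 15 thionocarbonate
Product: 16 methyl 2-[(1S)-2-{(4E)-6-[(tert-butyldiphenylsilyl)oxy]-4-methyl-1-[(phenoxycarbonothioyl)oxy]hex-4-en-1-yl}-2-methyl-3-oxocyclopentyl]-3-hydroxypent-4-enoate
Conditions: PPTS (cat.), MeOH, 0 to 25 °C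
Reagents that add atoms: none
Why: Acid-catalysed methanolysis should cleave the secondary triethylsilyl ether selectively, the primary tert-butyldiphenylsilyl ether and the thionocarbonate being far more robust.

Step 10
Reactants: 16 allylic alcohol
Product: 17 methyl 2-[(1S)-2-{(4E)-6-[(tert-butyldiphenylsilyl)oxy]-4-methyl-1-[(phenoxycarbonothioyl)oxy]hex-4-en-1-yl}-2-methyl-3-oxocyclopentyl]-3-oxopent-4-enoate
Conditions: Dess–Martin periodinane, CH2Cl2, 0 °C
Reagents that add atoms: none
Why: Dess–Martin oxidation of the allylic alcohol gives the α-substituted 3-oxopent-4-enoate (vinyl ketone C1=C2–C3=O) under neutral conditions just before it is needed as the radical acceptor.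

Step 11
Reactants: 17 cyclopentanone thionocarbonate
Product: 18 methyl (5S,9R,10S)-15-[(tert-butyldiphenylsilyl)oxy]-3,8-dioxo-17,18-dinorlabd-13E-en-19-oate
Conditions: (Me3Si)3SiH and AIBN added by syringe pump over 8 h, toluene (0.005 M), 90 °C
Reagents that add atoms: none
Why: The silyl radical adds to the thiocarbonyl sulfur and the C9–O bond fragments to a secondary C9 radical, which adds 3-exo-trig to the C8 carbonyl to give a bicyclo[3.1.0]hexan-1-oxyl radical; strain-releasing β-scission of its C8–C10 bond turns the cyclopentanone into the cyclohexanone ring B and leaves a tertiary, nucleophilic radical at C10, which adds to the terminal carbon C1 of the vinyl ketone, and the electrophilic C2 radical takes hydrogen from the silane to carry the chain. The closest known reaction type is the Dowd–Beckwith ring expansion (radical 1,2-acyl shift through a cyclopropyloxy radical) run in tandem with a Giese-type radical cyclisation. Ring B arises by 3-exo-trig closure followed by ring opening (net one-carbon expansion) and ring A closes 6-endo-trig. C10 is controlled by C5: in the chair-like transition state the C4 arm is equatorial on ring B, as in the second ring closure of radical polyene cyclisations, which should give the trans-decalin with the C10 methyl β, while C9 and C4 form as mixtures that are corrected later (C9 next to the C8 ketone, C4 enolisable). The step needs ring expansion to outrun hydrogen transfer and 6-endo to beat 5-exo closure: the first is secured by slow addition at high dilution and by the gain from a secondary to a tertiary radical with relief of cyclopentanone strain, the second by polarity matching at the enone β-carbon with the carbonyl inside the forming ring, and the trans arrangement of the C9 and C4 arms on the five-membered ring should make the competing 7-endo attack of the C9 radical on C1 strained.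

Step 12
Reactants: 18 diketo ester
Product: 20 methyl (5S,9S,10S)-15-[(tert-butyldiphenylsilyl)oxy]-3-oxo-18-norlabda-8(17),13E-dien-19-oate, via potassium enolate 19 (not isolated)
Conditions: Ph3PCH3Br, KOt-Bu (excess), THF, 0 to 50 °C
Reagents that add atoms: methyltriphenylphosphonium bromide, C[P+](c1ccccc1)(c1ccccc1)c1ccccc1.[Br-]
Why: Wittig methylenation in which excess base first converts the β-keto ester into its enolate (shielding C3) and equilibrates C9 to the equatorial β side chain, so that only the C8 ketone should be olefinated to the exocyclic C8=C17 alkene.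

Step 13
Reactants: 20 β-keto ester
Product: 21 methyl (4R,5R,9S,10R)-15-[(tert-butyldiphenylsilyl)oxy]-3-oxolabda-8(17),13E-dien-19-oate
Conditions: K2CO3, MeI, acetone, 25 °C
Reagents that add atoms: iodomethane, CI
Why: C-Alkylation of the β-keto ester enolate, in which the axial C10 methyl blocks the β face of the C3=C4 enolate so that iodomethane should enter from the α face and leave the ester axial (4α-CH3, 4β-CO2CH3).

Step 14
Reactants: 21 3-ketone
Product: 22 methyl (3R,4R,5R,9S,10R)-15-[(tert-butyldiphenylsilyl)oxy]-3-hydroxylabda-8(17),13E-dien-19-oate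
Conditions: LiBH(s-Bu)3, THF, −78 °C
Reagents that add atoms: none
Why: Ketone reduction with a bulky trialkylborohydride, for which axial approach is blocked by H-1α and H-5α, so that hydride should be delivered equatorially to give the axial 3α-alcohol while the hindered C19 ester is left alone.

Step 15
Reactants: 22 3α-alcohol
Product: 23 methyl (3R,4R,5R,9S,10R)-3-acetoxy-15-[(tert-butyldiphenylsilyl)oxy]labda-8(17),13E-dien-19-oate
Conditions: Ac2O, DMAP, pyridine, 40 °C
Reagents that add atoms: acetic anhydride, CC(=O)OC(C)=O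
Why: DMAP-catalysed acylation esterifies the hindered axial alcohol while the C15 oxygen is still silylated.

Step 16
Reactants: 23 silyl ether acetate
Product: 24 methyl (3R,4R,5R,9S,10R)-3-acetoxy-15-hydroxylabda-8(17),13E-dien-19-oate
Conditions: Bu4NF, AcOH, THF, 25 °C
Reagents that add atoms: none
Why: Fluoride-mediated desilylation buffered with acetic acid should free the primary allylic alcohol without acyl migration or ester cleavage.

**Compound list**

1 | geraniol, (2E)-3,7-dimethylocta-2,6-dien-1-ol | CC(C)=CCC/C(C)=C/CO | starting material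
2 | tert-butyl{[(2E)-3,7-dimethylocta-2,6-dien-1-yl]oxy}diphenylsilane | CC(C)=CCC/C(C)=C/CO[Si](c1ccccc1)(c1ccccc1)C(C)(C)C | intermediate
3 | tert-butyl{[(2E)-5-(3,3-dimethyloxiran-2-yl)-3-methylpent-2-en-1-yl]oxy}diphenylsilane (racemic epoxide) | CC1(C)OC1CC/C(C)=C/CO[Si](c2ccccc2)(c2ccccc2)C(C)(C)C | intermediate (not isolated)
4 | (4E)-6-[(tert-butyldiphenylsilyl)oxy]-4-methylhex-4-enal | O=CCC/C(C)=C/CO[Si](c1ccccc1)(c1ccccc1)C(C)(C)C | intermediate
5 | 2-methylcyclopent-2-en-1-one | CC1=CCCC1=O | starting material
6 | dimethyl malonate | COC(=O)CC(=O)OC | starting material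
7 | dimethyl 2-[(1R,2S)-2-methyl-3-oxocyclopentyl]propanedioate | O=C1CC[C@@H](C(C(=O)OC)C(=O)OC)[C@@H]1C | intermediate
8 | methyl 2-[(1S,2S)-2-methyl-3-oxocyclopentyl]acetate | O=C1CC[C@@H](CC(=O)OC)[C@@H]1C | intermediate
9 | methyl 2-[(1S)-2-methyl-3-(trimethylsilyloxy)cyclopent-2-en-1-yl]acetate | C[Si](C)(C)OC1=C(C)[C@H](CC(=O)OC)CC1 | intermediate
10 | acrolein | C=CC=O | starting material
11 | lithium ester enolate of 9 | C[Si](C)(C)OC1=C(C)[C@H](C=C([O-])OC)CC1.[Li+] | intermediate (not isolated)
12 | lithium aldolate from 11 and acrolein (C3, C4 mixture) | C[Si](C)(C)OC1=C(C)[C@H](C(C(=O)OC)C([O-])C=C)CC1.[Li+] | intermediate (not isolated)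
13 | methyl 2-[(1S)-2-methyl-3-(trimethylsilyloxy)cyclopent-2-en-1-yl]-3-(triethylsilyloxy)pent-4-enoate | C[Si](C)(C)OC1=C(C)[C@H](C(C(=O)OC)C(O[Si](CC)(CC)CC)C=C)CC1 | intermediate
14 | methyl 2-[(1S)-2-{(4E)-6-[(tert-butyldiphenylsilyl)oxy]-1-hydroxy-4-methylhex-4-en-1-yl}-2-methyl-3-oxocyclopentyl]-3-(triethylsilyloxy)pent-4-enoate | O=C1CC[C@@H](C(C(=O)OC)C(O[Si](CC)(CC)CC)C=C)C1(C)C(O)CC/C(C)=C/CO[Si](c2ccccc2)(c2ccccc2)C(C)(C)C | intermediate
15 | methyl 2-[(1S)-2-{(4E)-6-[(tert-butyldiphenylsilyl)oxy]-4-methyl-1-[(phenoxycarbonothioyl)oxy]hex-4-en-1-yl}-2-methyl-3-oxocyclopentyl]-3-(triethylsilyloxy)pent-4-enoate | O=C1CC[C@@H](C(C(=O)OC)C(O[Si](CC)(CC)CC)C=C)C1(C)C(OC(=S)Oc2ccccc2)CC/C(C)=C/CO[Si](c2ccccc2)(c2ccccc2)C(C)(C)C | intermediate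
16 | methyl 2-[(1S)-2-{(4E)-6-[(tert-butyldiphenylsilyl)oxy]-4-methyl-1-[(phenoxycarbonothioyl)oxy]hex-4-en-1-yl}-2-methyl-3-oxocyclopentyl]-3-hydroxypent-4-enoate | O=C1CC[C@@H](C(C(=O)OC)C(O)C=C)C1(C)C(OC(=S)Oc2ccccc2)CC/C(C)=C/CO[Si](c2ccccc2)(c2ccccc2)C(C)(C)C | intermediate
17 | methyl 2-[(1S)-2-{(4E)-6-[(tert-butyldiphenylsilyl)oxy]-4-methyl-1-[(phenoxycarbonothioyl)oxy]hex-4-en-1-yl}-2-methyl-3-oxocyclopentyl]-3-oxopent-4-enoate | O=C1CC[C@@H](C(C(=O)OC)C(=O)C=C)C1(C)C(OC(=S)Oc2ccccc2)CC/C(C)=C/CO[Si](c2ccccc2)(c2ccccc2)C(C)(C)C | intermediate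
18 | methyl (5S,9R,10S)-15-[(tert-butyldiphenylsilyl)oxy]-3,8-dioxo-17,18-dinorlabd-13E-en-19-oate (5α-H, 10β-CH3, trans-decalin; C4 open; C9 shown equatorial, its epimer converges in step 12) | O=C1CC[C@@H]2[C@](C)(CCC(=O)C2C(=O)OC)[C@H]1CC/C(C)=C/CO[Si](c3ccccc3)(c3ccccc3)C(C)(C)C | intermediate
19 | potassium C3–C4 enolate of 18 | O=C1CC[C@@H]2[C@](C)(CCC([O-])=C2C(=O)OC)[C@H]1CC/C(C)=C/CO[Si](c3ccccc3)(c3ccccc3)C(C)(C)C.[K+] | intermediate (not isolated)
20 | methyl (5S,9S,10S)-15-[(tert-butyldiphenylsilyl)oxy]-3-oxo-18-norlabda-8(17),13E-dien-19-oate (C4 open) | C=C1CC[C@@H]2[C@](C)(CCC(=O)C2C(=O)OC)[C@H]1CC/C(C)=C/CO[Si](c3ccccc3)(c3ccccc3)C(C)(C)C | intermediate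
21 | methyl (4R,5R,9S,10R)-15-[(tert-butyldiphenylsilyl)oxy]-3-oxolabda-8(17),13E-dien-19-oate | C=C1CC[C@@H]2[C@](C)(CCC(=O)[C@]2(C)C(=O)OC)[C@H]1CC/C(C)=C/CO[Si](c3ccccc3)(c3ccccc3)C(C)(C)C | intermediate
22 | methyl (3R,4R,5R,9S,10R)-15-[(tert-butyldiphenylsilyl)oxy]-3-hydroxylabda-8(17),13E-dien-19-oate (3α-OH) | C=C1CC[C@@H]2[C@](C)(CC[C@@H](O)[C@]2(C)C(=O)OC)[C@H]1CC/C(C)=C/CO[Si](c3ccccc3)(c3ccccc3)C(C)(C)C | intermediate
23 | methyl (3R,4R,5R,9S,10R)-3-acetoxy-15-[(tert-butyldiphenylsilyl)oxy]labda-8(17),13E-dien-19-oate | C=C1CC[C@@H]2[C@](C)(CC[C@@H](OC(C)=O)[C@]2(C)C(=O)OC)[C@H]1CC/C(C)=C/CO[Si](c3ccccc3)(c3ccccc3)C(C)(C)C | intermediate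
24 | methyl (3R,4R,5R,9S,10R)-3-acetoxy-15-hydroxylabda-8(17),13E-dien-19-oate (3α-acetoxy) | C=C1CC[C@@H]2[C@](C)(CC[C@@H](OC(C)=O)[C@]2(C)C(=O)OC)[C@H]1CC/C(C)=C/CO | target

**Count and risks**

Total step count: 16. Longest linear sequence: 14 (steps 3–16, from 2-methylcyclopent-2-en-1-one).

Step 11 (key step). What may go wrong: hydrogen transfer from the silane to the C9 radical before it has closed on the C8 carbonyl, or to the C10 radical before ring A has closed (premature reduction), together with thermal loss of the vinyl ketone during the slow, hot fragmentation of the hindered thionocarbonate. The fallback sets out from 13 and 4 and comes back at 18; it puts the radical leaving group on C9 in the C9–C10 bond-forming event and cleaves it at room temperature. Aldehyde 4 with PhSeH and ZnCl2 should give the selenoacetal tert-butyl{[(2E)-3-methyl-6,6-bis(phenylselanyl)hex-2-en-1-yl]oxy}diphenylsilane F1. SnCl4 (CH2Cl2, −78 °C) ionises one C–Se bond of F1 and silyl enol ether 13 is α-selenoalkylated to methyl 2-[(1S)-2-{(4E)-6-[(tert-butyldiphenylsilyl)oxy]-4-methyl-1-(phenylselanyl)hex-4-en-1-yl}-2-methyl-3-oxocyclopentyl]-3-(triethylsilyloxy)pent-4-enoate F2. PPTS in MeOH should give the corresponding 3-hydroxypent-4-enoate F3, and MnO2 (which leaves the selenide alone) the 3-oxopent-4-enoate F4. Bu3SnH (syringe pump) with Et3B/air in benzene at 25 °C then releases the same C9 radical from the C–Se bond, so that ring expansion and ring A closure run at a temperature at which hydrogen transfer is held back by dilution and the vinyl ketone is not stressed, and 18 is reached again.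

Step 3. What may go wrong: insufficient discrimination of the enone faces in the ion-pair Michael addition, which would erode the enantiomeric purity at C5, the only centre that controls all others. The fallback sets out from 5 and comes back at 8, with a predictable sense of induction. Reduction of 5 with BH3·SMe2 and (R)-1-methyl-3,3-diphenyltetrahydro-1H,3H-pyrrolo[1,2-c][1,3,2]oxazaborole (Corey–Bakshi–Shibata reduction) should give (S)-2-methylcyclopent-2-en-1-ol F5. Johnson–Claisen rearrangement (MeC(OMe)3, cat. EtCO2H, 140 °C) transfers the carbinol configuration suprafacially to C5 and gives methyl 2-[(1S)-2-methylcyclopent-2-en-1-yl]acetate F6. Hydroboration–oxidation (BH3·SMe2, 0 °C; NaOH, H2O2) anti to the acetate arm gives methyl 2-[(1S,2R,3R)-3-hydroxy-2-methylcyclopentyl]acetate F7. Dess–Martin oxidation followed by equilibration of the α-methyl centre with DBU gives 8.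

Step 5. What may go wrong: incomplete equilibration, so that part of the material goes to the less substituted C7=C8 enol ether (which would mis-direct the aldol of step 7), and hydrolytic loss of the silyl enol ether on handling. The fallback sets out from 5 and comes back at 9 and makes no compound outside the list (F0). A Mukaiyama–Michael addition of 1-methoxy-1-(trimethylsilyloxy)ethene to 5, catalysed by (S)-3,3-diphenyl-1-(o-tolyl)tetrahydro-1H,3H-pyrrolo[1,2-c][1,3,2]oxazaborole activated with Tf2NH (CH2Cl2, −78 °C), forms C4–C5 and passes the silyl group to the C8 oxygen, so that 9 arises directly as the single enol ether regioisomer without any enolisation step.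

Further compounds
F1 | step 11 | tert-butyl{[(2E)-3-methyl-6,6-bis(phenylselanyl)hex-2-en-1-yl]oxy}diphenylsilane | c1ccccc1[Se]C([Se]c1ccccc1)CC/C(C)=C/CO[Si](c1ccccc1)(c1ccccc1)C(C)(C)C
F2 | step 11 | methyl 2-[(1S)-2-{(4E)-6-[(tert-butyldiphenylsilyl)oxy]-4-methyl-1-(phenylselanyl)hex-4-en-1-yl}-2-methyl-3-oxocyclopentyl]-3-(triethylsilyloxy)pent-4-enoate | O=C1CC[C@@H](C(C(=O)OC)C(O[Si](CC)(CC)CC)C=C)C1(C)C([Se]c2ccccc2)CC/C(C)=C/CO[Si](c2ccccc2)(c2ccccc2)C(C)(C)C
F3 | step 11 | methyl 2-[(1S)-2-{(4E)-6-[(tert-butyldiphenylsilyl)oxy]-4-methyl-1-(phenylselanyl)hex-4-en-1-yl}-2-methyl-3-oxocyclopentyl]-3-hydroxypent-4-enoate | O=C1CC[C@@H](C(C(=O)OC)C(O)C=C)C1(C)C([Se]c2ccccc2)CC/C(C)=C/CO[Si](c2ccccc2)(c2ccccc2)C(C)(C)C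
F4 | step 11 | methyl 2-[(1S)-2-{(4E)-6-[(tert-butyldiphenylsilyl)oxy]-4-methyl-1-(phenylselanyl)hex-4-en-1-yl}-2-methyl-3-oxocyclopentyl]-3-oxopent-4-enoate | O=C1CC[C@@H](C(C(=O)OC)C(=O)C=C)C1(C)C([Se]c2ccccc2)CC/C(C)=C/CO[Si](c2ccccc2)(c2ccccc2)C(C)(C)C
F5 | step 3 | (S)-2-methylcyclopent-2-en-1-ol | O[C@H]1CCC=C1C
F6 | step 3 | methyl 2-[(1S)-2-methylcyclopent-2-en-1-yl]acetate | COC(=O)C[C@@H]1CCC=C1C
F7 | step 3 | methyl 2-[(1S,2R,3R)-3-hydroxy-2-methylcyclopentyl]acetate | O[C@@H]1CC[C@@H](CC(=O)OC)[C@H]1C
F0 | step 5 | none | none
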